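The small charge of Q in the winter run says little about E: 84.8% of the charge is L at 0.167 min and 98.5% at 2.00 min, which by that reading leaves about 1.50% for Q. The noon run is the informative one.

| flask | Q | E | remark | time |
|---|---|---|---|---|
| winter | 0.0029 M | 5 µM | run made earlier |  |
| noon | 0.23 M | 5 µM | run made earlier |  |
| larch | 0.0020 M | 5.0 µM |  | 2.5 min |
| oak | 0.0060 M | 5.0 µM |  | 2.5 min |
| birch | 0.015 M | 5.0 µM |  | 2.5 min |
| maple | 0.050 M | 5.0 µM |  | 2.5 min |
| alder | 0.15 M | 5.0 µM |  | 2.5 min |

| run | time / min | L / % |
|---|---|---|
| winter | 0.167 | 84.8 |
| winter | 0.417 | 93.0 |
| winter | 0.667 | 96.9 |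
| winter | 1.00 | 97.1 |
| winter | 1.50 | 98.2 |
| winter | 2.00 | 98.5 |
| winter | 2.50 | 98.1 |
| noon | 0.167 | 2.1 |
| noon | 0.417 | 2.6 |
| noon | 0.667 | 2.6 |
| noon | 1.00 | 3.5 |
| noon | 1.50 | 3.7 |
| noon | 2.00 | 4.1 |
| noon | 2.50 | 3.0 |

(standard deviation of a reading: 0.5 percentage points)

- the earlier runs were read with a standard deviation of 0.5 percentage points
- steps that have been proposed: Q + E -> L + E; 2 E -> X
- "hardly changes" means that all values lie within two and a half points (for a concentration: within two and a half percent of the largest)

- [L] at the end for larch, oak, birch, maple, alder, in this order
- how that number moves from the first to the last of them (falls all the way / rises all the way / hardly changes / rises, then falls / falls, then rises)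

I order the noon run by time. On the first rung, L in the noon run reads 2.1% of the charge at 0.167 min. Over the last three noon readings it averages 3.60%, so the first noon reading already holds 58.3% of that level. On the next rung, from the noon reading at 0.667 min to that average, L gains about 1 percentage point, with a scatter of 0.5 points on each reading. The last rung is the window itself, and the first noon reading comes far earlier than its end. Yet about 96.4% of the noon charge remains as Q, so I take the stall at noon to be a loss of E, perhaps the proposed step in which two E give X.

I therefore carry one quantity, the budget: the L made per E charged within the window, the total turnover number, read at noon as 1660. The winter charge is 580 per E, below the budget, so the winter run does not test it, and I assume that it holds for each charge. For larch it covers 4.14 times the charge and for oak 1.38 times, so on this reckoning Q is the limiting reagent in both. It covers 55.2% of birch, 16.6% of maple and 5.52% of alder.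

The forecast gives 99.0%, 91.7%, 52.0%, 17.0% and 5.73% of the charges, in its words “a row that rises and then plateaus”, and for the concentrations of L its shape is rises all the way. At oak it stops at 91.7% of the charge, whereas my budget covers more than that charge.

    Q + E → L + E, rate k1*[Q]*[E]/(1 + ([Q]/Km1) + ([Q]/Ksi1)^2) (9.70 mM, 24.0 mM, k = 1.80 × 10⁵ L mol⁻¹ s⁻¹)
    2 E → X (k = 98000 L mol⁻¹ s⁻¹)

The flask gives 98.8%, 98.1%, 94.7%, 46.7% and 8.51% of the charges as L, so the row of concentrations rises, then falls, turning at a Q concentration of 0.039 M. E stands at 0.676% of its charge at the end of maple and 0.676% at the end of alder. Maple makes 4660 L per E charged, more than the budget of 1660 read at noon. Alder, where the budget covers 5.52% of the charge, has 8.51% as L and makes 2560 L per E charged.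

The data are simulated for an exercise, noise included.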